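Locants (azulene numbering): C3 = quaternary C(CH3) carbon, C3a/C8a = ring fusion, C4 = C(=CH2) carbon, C8 = C(CH3)2; C1' = side-chain CH(CH2OAc) on C3; C4'' = lactone carbon bonded to C1', C5'' = its OCH2 neighbour.
Retrosynthesis cuts, in order: the acetate; C1'–C4'' (imide enolate + 5-alkoxybutenolide); C4=CH2 (back to a C4 ketone); C8–C8a, which opens the seven-membered ring; the C3a–C4 and C4–C5 bonds at the ketone carbon (enol triflate + CO + alkylzinc); the allyl group on C3.
Enabling feature: C8 (CMe2) is bonded to ring-fusion carbon C8a, and C8a is β to C4 once C4 is a ketone, so the quaternary–tertiary C8–C8a bond is that of a tertiary radical adding to the β-carbon of a cyclopent-1-enyl ketone with closure of the seven-membered ring.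
Forward: the five-membered ring comes from the starting keto ester and receives its quaternary carbon by decarboxylative allylation; the C5–C8 chain is attached by carbonylative coupling; the radical step closes the seven-membered ring; the side chain and lactone are joined last.
Stereochemistry: C3 from the (S)-t-BuPHOX palladium catalyst; C8a and C3a from C3 during the cyclisation; C1' from an (R)-benzyloxazolidinone; C4'' from the (5S)-menthyloxy group of the butenolide.

Key step: step 9

Remark: (5S)-5-(d-menthyloxy)furan-2(5H)-one (23) is taken as a purchased reagent; it is otherwise two steps from furfural and (+)-menthol.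

Step 1
Reactants: 1 methyl 2-oxocyclopentane-1-carboxylate; 2 prop-2-en-1-ol
Product: 3 prop-2-en-1-yl 2-oxocyclopentane-1-carboxylate
Conditions: 2 (3 equiv), DMAP (10 mol %), toluene, reflux, 4 Å MS
Reagents that add atoms: none
Why: Transesterification of a β-keto ester (DMAP catalysis through the enol/acylketene pathway) is driven to the allyl ester by removal of methanol; no stereocentre is involved.

Step 2
Reactants: 3 prop-2-en-1-yl 2-oxocyclopentane-1-carboxylate
Product: 4 prop-2-en-1-yl 1-methyl-2-oxocyclopentane-1-carboxylate (racemic)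
Conditions: MeI, K2CO3, acetone, reflux
Reagents that add atoms: iodomethane, CI
Why: C-Alkylation of the β-keto ester enolate with iodomethane builds the quaternary carbon as a racemate, which is acceptable because the next step destroys and re-forms this centre.

Step 3
Reactants: 4 prop-2-en-1-yl 1-methyl-2-oxocyclopentane-1-carboxylate
Product: 5 (2S)-2-methyl-2-(prop-2-en-1-yl)cyclopentan-1-one
Conditions: Pd2(dba)3 (2.5 mol %), (S)-t-BuPHOX (6 mol %), toluene, 30 °C
Reagents that add atoms: none
Why: Decarboxylative asymmetric allylic alkylation (Tsuji–Trost type, Pd/PHOX): both enantiomers of 4 lose CO2 to the same achiral enolate/π-allylpalladium pair, and the (S)-t-BuPHOX ligand, which gives the (S)-2-allyl-2-methyl ketone in the cyclohexanone series, should set the quaternary carbon as S here.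

Step 4
Reactants: 5 (2S)-2-methyl-2-(prop-2-en-1-yl)cyclopentan-1-one
Product: 7 2-[(1S)-1-methyl-2-oxocyclopentyl]acetaldehyde, via ozonide 6 (not isolated)
Conditions: O3, CH2Cl2, −78 °C; then PPh3, −78 °C → rt
Reagents that add atoms: ozone, O=[O+][O-]
Why: Ozonolysis with phosphine work-up cleaves the only C=C bond to the aldehyde and leaves the ketone and the quaternary centre untouched.

Step 5
Reactants: 7 2-[(1S)-1-methyl-2-oxocyclopentyl]acetaldehyde
Product: 8 (2S)-2-(2-hydroxyethyl)-2-methylcyclopentan-1-one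
Conditions: NaBH4 (0.3 equiv), CH2Cl2/EtOH (7:3), −78 °C
Reagents that add atoms: none
Why: Chemoselective borohydride reduction: at −78 °C an aldehyde is reduced much faster than a ketone flanked by a quaternary carbon, so only the primary alcohol should form.

Step 6
Reactants: 8 (2S)-2-(2-hydroxyethyl)-2-methylcyclopentan-1-one
Product: 9 (2S)-2-[2-(tert-butyldiphenylsilyloxy)ethyl]-2-methylcyclopentan-1-one
Conditions: TBDPSCl, imidazole, DMF, rt
Reagents that add atoms: tert-butyl(chloro)diphenylsilane, CC(C)(C)[Si](Cl)(c1ccccc1)c1ccccc1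
Why: Silylation of a primary alcohol under imidazole catalysis; TBDPS is chosen for its bulk (it marks the larger arm of C3 for the key step) and for its stability to amide bases, organozinc reagents, iron hydride and the titanium–zinc methylene reagent.

Step 7
Reactants: 9 (2S)-2-[2-(tert-butyldiphenylsilyloxy)ethyl]-2-methylcyclopentan-1-one
Product: 11 (5S)-5-[2-(tert-butyldiphenylsilyloxy)ethyl]-5-methylcyclopent-1-en-1-yl trifluoromethanesulfonate, via potassium enolate 10 (not isolated)
Conditions: KHMDS, THF, −78 °C; then PhNTf2, −78 → 0 °C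
Reagents that add atoms: N-phenylbis(trifluoromethanesulfonimide), O=S(=O)(N(c1ccccc1)S(=O)(=O)C(F)(F)F)C(F)(F)F
Why: Enol triflate formation: the ketone can enolise only towards CH2 (the other α-carbon is quaternary), and the potassium enolate is O-sulfonylated by PhNTf2.

Step 8
Reactants: 11 (5S)-5-[2-(tert-butyldiphenylsilyloxy)ethyl]-5-methylcyclopent-1-en-1-yl trifluoromethanesulfonate; 12 5-bromo-2-methylpent-1-ene
Product: 14 1-[(5S)-5-[2-(tert-butyldiphenylsilyloxy)ethyl]-5-methylcyclopent-1-en-1-yl]-5-methylhex-5-en-1-one, via alkylzinc bromide 13 (not isolated)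
Conditions: 12, Zn dust, LiCl, THF, 40 °C; then 11, Pd(PPh3)4 (5 mol %), CO (1 atm), THF/NMP, 50 °C
Reagents that add atoms: carbon monoxide, [C-]#[O+]
Why: Carbonylative Negishi coupling: oxidative addition of Pd(0) to the enol triflate, CO insertion into the hindered alkenyl–Pd bond and transmetalation from the alkylzinc bromide (made by direct zinc insertion in the presence of LiCl, which tolerates the 1,1-disubstituted alkene) give the enone after reductive elimination.

Step 9
Reactants: 14 1-[(5S)-5-[2-(tert-butyldiphenylsilyloxy)ethyl]-5-methylcyclopent-1-en-1-yl]-5-methylhex-5-en-1-one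
Product: 15 (3S,3aR,8aR)-3-[2-(tert-butyldiphenylsilyloxy)ethyl]-3,8,8-trimethyl-2,3,3a,5,6,7,8,8a-octahydroazulen-4(1H)-one (cis-fused)
Conditions: Fe(acac)3 (30 mol %), PhSiH3 (2.5 equiv), EtOH/(CH2OH)2 (5:1), 60 °C, 0.01 M
Reagents that add atoms: none
Why: An iron hydride formed from Fe(acac)3 and PhSiH3 transfers a hydrogen atom to the CH2 terminus of the electron-rich 1,1-disubstituted alkene; the resulting nucleophilic tertiary radical adds to the electrophilic β-carbon C8a of the cyclopentenyl ketone, and the α-keto radical is reduced to the iron enolate and protonated by ethanol at C3a. The closest known reaction type is the metal-hydride HAT-initiated reductive olefin–enone (Giese) coupling, which forms quaternary carbons and has been used for ring closure. The seven-membered ring closes 7-endo-trig; the 6-exo alternative would attack the α-carbon against the polarity of radical and acceptor and would join two fully substituted carbons beside C3. C8a should be set by attack on the cyclopentene face anti to the CH2CH2OTBDPS arm of C3 (syn to methyl), and C3a by protonation of the enolate anti to the new CMe2 carbon, which gives the cis fusion; C3a is α to the ketone and can be equilibrated if needed. The step needs chemoselective hydrogen-atom transfer to the isopropenyl group, 7-endo regioselectivity and facial selectivity at C8a: alkene electronics and polarity matching secure the first two, whereas the third rests only on the size difference of the two C3 substituents, which is why the bulky silyl ether and high dilution are used.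

Step 10
Reactants: 15 (3S,3aR,8aR)-3-[2-(tert-butyldiphenylsilyloxy)ethyl]-3,8,8-trimethyl-2,3,3a,5,6,7,8,8a-octahydroazulen-4(1H)-one
Product: 16 tert-butyl{2-[(3S,3aS,8aR)-3,8,8-trimethyl-4-methylidenedecahydroazulen-3-yl]ethoxy}diphenylsilane
Conditions: Zn, CH2Br2, TiCl4, THF, −40 → 5 °C (pre-formed reagent); then 15, CH2Cl2, 0 °C → rt
Reagents that add atoms: dibromomethane, BrCBr
Why: Takai–Lombardo methylenation, a non-basic zinc/titanium methylene transfer that converts hindered enolisable ketones without epimerising the adjacent ring-fusion centre C3a and leaves the silyl ether alone.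

Step 11
Reactants: 16 tert-butyl{2-[(3S,3aS,8aR)-3,8,8-trimethyl-4-methylidenedecahydroazulen-3-yl]ethoxy}diphenylsilane
Product: 17 2-[(3S,3aS,8aR)-3,8,8-trimethyl-4-methylidenedecahydroazulen-3-yl]ethan-1-ol
Conditions: TBAF, THF, rt
Reagents that add atoms: none
Why: Fluoride cleaves the Si–O bond; nothing else in 16 reacts.

Step 12
Reactants: 17 2-[(3S,3aS,8aR)-3,8,8-trimethyl-4-methylidenedecahydroazulen-3-yl]ethan-1-ol
Product: 19 2-[(3S,3aS,8aR)-3,8,8-trimethyl-4-methylidenedecahydroazulen-3-yl]acetic acid, via aldehyde 18 (not isolated)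
Conditions: TEMPO (20 mol %), PhI(OAc)2 (2.2 equiv), MeCN/H2O (1:1), rt
Reagents that add atoms: water, O
Why: TEMPO/PhI(OAc)2 oxidation in aqueous acetonitrile takes the primary alcohol through the aldehyde and its hydrate to the carboxylic acid and spares the 1,1-disubstituted alkene.

Step 13
Reactants: 19 2-[(3S,3aS,8aR)-3,8,8-trimethyl-4-methylidenedecahydroazulen-3-yl]acetic acid; 20 (4R)-4-benzyl-1,3-oxazolidin-2-one
Product: 22 (4R)-4-benzyl-3-{2-[(3S,3aS,8aR)-3,8,8-trimethyl-4-methylidenedecahydroazulen-3-yl]acetyl}-1,3-oxazolidin-2-one, via mixed pivalic anhydride 21 (not isolated)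
Conditions: PivCl, Et3N, THF, −20 °C; then 20, LiCl, −20 °C → rt
Reagents that add atoms: none
Why: N-Acylation of the oxazolidinone auxiliary through the mixed pivalic anhydride with LiCl/Et3N; the oxazolidinone attacks the less hindered, substrate-derived carbonyl.

Step 14
Reactants: 22 (4R)-4-benzyl-3-{2-[(3S,3aS,8aR)-3,8,8-trimethyl-4-methylidenedecahydroazulen-3-yl]acetyl}-1,3-oxazolidin-2-one; 23 (5S)-5-{[(1S,2R,5S)-5-methyl-2-(propan-2-yl)cyclohexyl]oxy}furan-2(5H)-one
Product: 25 (4R)-4-benzyl-3-[(2R)-2-{(2S,3R)-2-[(1S,2R,5S)-5-methyl-2-(propan-2-yl)cyclohexyl]oxy-5-oxooxolan-3-yl}-2-[(3R,3aS,8aR)-3,8,8-trimethyl-4-methylidenedecahydroazulen-3-yl]acetyl]-1,3-oxazolidin-2-one, via lithium enolate 24 (not isolated)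
Conditions: LDA, THF, −78 °C; then 23, −78 → −40 °C; AcOH
Reagents that add atoms: none
Why: Michael addition under double reagent control: the chelated (Z)-lithium enolate of the (R)-benzyloxazolidinone imide reacts on the face opposite the benzyl group, which sets C1' (R), and the 5-alkoxybutenolide is attacked at its β-carbon anti to the menthyloxy group, which sets C4'' (R); since each partner exposes one face, both centres are fixed whatever the rotamer of the open transition state.

Step 15
Reactants: 25 (4R)-4-benzyl-3-[(2R)-2-{(2S,3R)-2-[(1S,2R,5S)-5-methyl-2-(propan-2-yl)cyclohexyl]oxy-5-oxooxolan-3-yl}-2-[(3R,3aS,8aR)-3,8,8-trimethyl-4-methylidenedecahydroazulen-3-yl]acetyl]-1,3-oxazolidin-2-one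
Product: 28 (4R)-4-{(1R)-2-hydroxy-1-[(3R,3aS,8aR)-3,8,8-trimethyl-4-methylidenedecahydroazulen-3-yl]ethyl}oxolan-2-one, via hydroxymethyl menthyloxy lactone 26 (not isolated), via dihydroxy acid 27 (not isolated)
Conditions: NaBH4, THF/H2O (4:1), 0 °C → rt; then 2 M KOH, rt; then 2 M HCl to pH 2, rt
Reagents that add atoms: none
Why: Borohydride reduces the activated imide carbonyl to the primary alcohol (reductive removal of the oxazolidinone auxiliary); alkaline borohydride then opens the lactone acetal, releases menthol and reduces the unmasked aldehyde before it can enolise (the established reductive removal of a 5-menthyloxy group); acidification closes the five-membered lactone in preference to the six-membered one, and no stereocentre is touched.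

Step 16
Reactants: 28 (4R)-4-{(1R)-2-hydroxy-1-[(3R,3aS,8aR)-3,8,8-trimethyl-4-methylidenedecahydroazulen-3-yl]ethyl}oxolan-2-one
Product: 29 (4R)-4-{(1R)-2-acetoxy-1-[(3R,3aS,8aR)-3,8,8-trimethyl-4-methylidenedecahydroazulen-3-yl]ethyl}oxolan-2-one (CNP0235949.1)
Conditions: Ac2O, pyridine, DMAP (cat.), CH2Cl2, 0 °C → rt
Reagents that add atoms: acetic anhydride, CC(=O)OC(C)=O
Why: DMAP-catalysed acetylation of the primary alcohol; lactone, alkene and all stereocentres are inert.

Compound list
1 | methyl 2-oxocyclopentane-1-carboxylate | COC(=O)C1CCCC1=O | starting material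
2 | prop-2-en-1-ol | C=CCO | starting material
3 | prop-2-en-1-yl 2-oxocyclopentane-1-carboxylate | C=CCOC(=O)C1CCCC1=O | intermediate
4 | prop-2-en-1-yl 1-methyl-2-oxocyclopentane-1-carboxylate (racemic) | C=CCOC(=O)C1(C)CCCC1=O | intermediate
5 | (2S)-2-methyl-2-(prop-2-en-1-yl)cyclopentan-1-one | O=C1CCC[C@@]1(C)CC=C | intermediate
6 | (2S)-2-methyl-2-(1,2,4-trioxolan-3-ylmethyl)cyclopentan-1-one (ozonide, both epimers at the trioxolane carbon) | O=C1CCC[C@@]1(C)CC2OCOO2 | intermediate
7 | 2-[(1S)-1-methyl-2-oxocyclopentyl]acetaldehyde | O=C1CCC[C@@]1(C)CC=O | intermediate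
8 | (2S)-2-(2-hydroxyethyl)-2-methylcyclopentan-1-one | O=C1CCC[C@@]1(C)CCO | intermediate
9 | (2S)-2-[2-(tert-butyldiphenylsilyloxy)ethyl]-2-methylcyclopentan-1-one | O=C1CCC[C@@]1(C)CCO[Si](c2ccccc2)(c3ccccc3)C(C)(C)C | intermediate
10 | potassium (5S)-5-[2-(tert-butyldiphenylsilyloxy)ethyl]-5-methylcyclopent-1-en-1-olate | [K+].[O-]C1=CCC[C@@]1(C)CCO[Si](c2ccccc2)(c3ccccc3)C(C)(C)C | intermediate
11 | (5S)-5-[2-(tert-butyldiphenylsilyloxy)ethyl]-5-methylcyclopent-1-en-1-yl trifluoromethanesulfonate | O=S(=O)(OC1=CCC[C@@]1(C)CCO[Si](c2ccccc2)(c3ccccc3)C(C)(C)C)C(F)(F)F | intermediate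
12 | 5-bromo-2-methylpent-1-ene | C=C(C)CCCBr | starting material
13 | (4-methylpent-4-en-1-yl)zinc bromide | C=C(C)CCC[Zn]Br | intermediate
14 | 1-[(5S)-5-[2-(tert-butyldiphenylsilyloxy)ethyl]-5-methylcyclopent-1-en-1-yl]-5-methylhex-5-en-1-one | C=C(C)CCCC(=O)C1=CCC[C@@]1(C)CCO[Si](c2ccccc2)(c3ccccc3)C(C)(C)C | intermediate
15 | (3S,3aR,8aR)-3-[2-(tert-butyldiphenylsilyloxy)ethyl]-3,8,8-trimethyl-2,3,3a,5,6,7,8,8a-octahydroazulen-4(1H)-one | O=C1CCCC(C)(C)[C@@H]2CC[C@@](C)(CCO[Si](c3ccccc3)(c4ccccc4)C(C)(C)C)[C@H]12 | intermediate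
16 | tert-butyl{2-[(3S,3aS,8aR)-3,8,8-trimethyl-4-methylidenedecahydroazulen-3-yl]ethoxy}diphenylsilane | C=C1CCCC(C)(C)[C@@H]2CC[C@@](C)(CCO[Si](c3ccccc3)(c4ccccc4)C(C)(C)C)[C@H]12 | intermediate
17 | 2-[(3S,3aS,8aR)-3,8,8-trimethyl-4-methylidenedecahydroazulen-3-yl]ethan-1-ol | C=C1CCCC(C)(C)[C@@H]2CC[C@@](C)(CCO)[C@H]12 | intermediate
18 | 2-[(3S,3aS,8aR)-3,8,8-trimethyl-4-methylidenedecahydroazulen-3-yl]acetaldehyde | C=C1CCCC(C)(C)[C@@H]2CC[C@@](C)(CC=O)[C@H]12 | intermediate
19 | 2-[(3S,3aS,8aR)-3,8,8-trimethyl-4-methylidenedecahydroazulen-3-yl]acetic acid | C=C1CCCC(C)(C)[C@@H]2CC[C@@](C)(CC(=O)O)[C@H]12 | intermediate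
20 | (4R)-4-benzyl-1,3-oxazolidin-2-one | O=C1N[C@H](Cc2ccccc2)CO1 | starting material
21 | 2,2-dimethylpropanoic 2-[(3S,3aS,8aR)-3,8,8-trimethyl-4-methylidenedecahydroazulen-3-yl]acetic anhydride | C=C1CCCC(C)(C)[C@@H]2CC[C@@](C)(CC(=O)OC(=O)C(C)(C)C)[C@H]12 | intermediate
22 | (4R)-4-benzyl-3-{2-[(3S,3aS,8aR)-3,8,8-trimethyl-4-methylidenedecahydroazulen-3-yl]acetyl}-1,3-oxazolidin-2-one | C=C1CCCC(C)(C)[C@@H]2CC[C@@](C)(CC(=O)N3C(=O)OC[C@H]3Cc4ccccc4)[C@H]12 | intermediate
23 | (5S)-5-{[(1S,2R,5S)-5-methyl-2-(propan-2-yl)cyclohexyl]oxy}furan-2(5H)-one | O=C1C=C[C@@H](O[C@H]2C[C@@H](C)CC[C@@H]2C(C)C)O1 | starting material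
24 | lithium (Z)-enolate of 22 | C=C1CCCC(C)(C)[C@@H]2CC[C@@](C)(/C=C(\[O-])N3C(=O)OC[C@H]3Cc4ccccc4)[C@H]12.[Li+] | intermediate
25 | (4R)-4-benzyl-3-[(2R)-2-{(2S,3R)-2-[(1S,2R,5S)-5-methyl-2-(propan-2-yl)cyclohexyl]oxy-5-oxooxolan-3-yl}-2-[(3R,3aS,8aR)-3,8,8-trimethyl-4-methylidenedecahydroazulen-3-yl]acetyl]-1,3-oxazolidin-2-one | C=C1CCCC(C)(C)[C@@H]2CC[C@@](C)([C@H](C(=O)N3C(=O)OC[C@H]3Cc4ccccc4)[C@@H]5[C@@H](O[C@H]6C[C@@H](C)CC[C@@H]6C(C)C)OC(=O)C5)[C@H]12 | intermediate
26 | (4R,5S)-4-{(1R)-2-hydroxy-1-[(3R,3aS,8aR)-3,8,8-trimethyl-4-methylidenedecahydroazulen-3-yl]ethyl}-5-{[(1S,2R,5S)-5-methyl-2-(propan-2-yl)cyclohexyl]oxy}oxolan-2-one | C=C1CCCC(C)(C)[C@@H]2CC[C@@](C)([C@H](CO)[C@@H]5[C@@H](O[C@H]6C[C@@H](C)CC[C@@H]6C(C)C)OC(=O)C5)[C@H]12 | intermediate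
27 | (3R,4R)-5-hydroxy-3-(hydroxymethyl)-4-[(3R,3aS,8aR)-3,8,8-trimethyl-4-methylidenedecahydroazulen-3-yl]pentanoic acid | C=C1CCCC(C)(C)[C@@H]2CC[C@@](C)([C@H](CO)[C@H](CO)CC(=O)O)[C@H]12 | intermediate
28 | (4R)-4-{(1R)-2-hydroxy-1-[(3R,3aS,8aR)-3,8,8-trimethyl-4-methylidenedecahydroazulen-3-yl]ethyl}oxolan-2-one | C=C1CCCC(C)(C)[C@@H]2CC[C@@](C)([C@H](CO)[C@@H]3COC(=O)C3)[C@H]12 | intermediate
29 | (4R)-4-{(1R)-2-acetoxy-1-[(3R,3aS,8aR)-3,8,8-trimethyl-4-methylidenedecahydroazulen-3-yl]ethyl}oxolan-2-one (CNP0235949.1) | C=C1CCCC(C)(C)[C@@H]2CC[C@@](C)([C@H](COC(C)=O)[C@@H]3COC(=O)C3)[C@H]12 | target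

Total step count: 16. Longest linear sequence: 16 steps (1 to 29); 2, 12, 20 and 23 enter as purchased reagents.

Steps most likely to fail

Step 9. What may go wrong: the tertiary radical may add to both faces of the cyclopentene, because methyl and the silyloxyethyl arm on C3 differ only modestly in size at the point of attachment. Hydrogenation of the isopropenyl group may also outrun the slow 7-endo closure. Fallback, which converges the ring-fusion epimers instead of separating them: setting out from 15 (taken as the epimer mixture), enolisation under equilibrating conditions (TMSCl, NaI, Et3N, MeCN) should give the more substituted trimethylsilyl enol ether F1. Saegusa–Ito oxidation (Pd(OAc)2, MeCN) should then give the C3a=C8a enone F2, in which both ring-fusion centres are erased. TBAF frees the hydroxy enone F3. Hydroxyl-directed homogeneous hydrogenation ([Ir(cod)(PCy3)(py)]PF6, H2, CH2Cl2) should deliver both hydrogens from the face of the CH2CH2OH arm, which is the face that carries H-3a and H-8a in the target, to give the cis-fused hydroxy ketone F4. Takai–Lombardo methylenation of F4 with excess reagent returns to the route at 17.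

Step 14. What may go wrong: C–C bond formation may stall, or give way to proton transfer and retro-Michael reaction, because the enolate carbon has a quaternary neighbour and the acceptor has the acetal substituent beside the reacting carbon. Fallback: setting out from 22, the chlorotitanium enolate (TiCl4, i-Pr2NEt, CH2Cl2, −78 → 0 °C) is added to unsubstituted furan-2(5H)-one, an acceptor with no group beside the reacting carbon, to give the imide lactone F5. C1' is still fixed by the auxiliary, whereas C4'' then rests on the topicity of the addition and its epimers are separated by chromatography. Sodium borohydride in THF/H2O removes the auxiliary from F5 and returns to the route at 28.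

Step 8. What may go wrong: direct, non-carbonylative coupling or protonation of the alkylzinc may compete with capture of the hindered acylpalladium intermediate. Fallback: setting out from 11, palladium-catalysed aminocarbonylation with N,O-dimethylhydroxylamine hydrochloride (Pd(OAc)2, Xantphos, CO, Et3N, toluene, 80 °C) gives the Weinreb amide F6. The Grignard reagent F7, made from 12 and magnesium in THF, adds once to F6, and the chelated adduct collapses on work-up to the enone, which returns to the route at 14.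

Further compounds
F1 | step 9 | tert-butyl{2-[(3S)-3,8,8-trimethyl-4-(trimethylsilyloxy)-1,2,3,5,6,7,8,8a-octahydroazulen-3-yl]ethoxy}diphenylsilane (both C8a epimers) | C[Si](C)(C)OC1=C2[C@](C)(CCO[Si](c3ccccc3)(c4ccccc4)C(C)(C)C)CCC2C(C)(C)CCC1
F2 | step 9 | (3S)-3-[2-(tert-butyldiphenylsilyloxy)ethyl]-3,8,8-trimethyl-2,3,5,6,7,8-hexahydroazulen-4(1H)-one | O=C1CCCC(C)(C)C2=C1[C@](C)(CCO[Si](c3ccccc3)(c4ccccc4)C(C)(C)C)CC2
F3 | step 9 | (3S)-3-(2-hydroxyethyl)-3,8,8-trimethyl-2,3,5,6,7,8-hexahydroazulen-4(1H)-one | O=C1CCCC(C)(C)C2=C1[C@](C)(CCO)CC2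
F4 | step 9 | (3S,3aR,8aR)-3-(2-hydroxyethyl)-3,8,8-trimethyl-2,3,3a,5,6,7,8,8a-octahydroazulen-4(1H)-one | O=C1CCCC(C)(C)[C@@H]2CC[C@@](C)(CCO)[C@H]12
F5 | step 14 | (4R)-4-benzyl-3-{(2R)-2-[(3R)-5-oxooxolan-3-yl]-2-[(3R,3aS,8aR)-3,8,8-trimethyl-4-methylidenedecahydroazulen-3-yl]acetyl}-1,3-oxazolidin-2-one | C=C1CCCC(C)(C)[C@@H]2CC[C@@](C)([C@H](C(=O)N3C(=O)OC[C@H]3Cc4ccccc4)[C@@H]5COC(=O)C5)[C@H]12
F6 | step 8 | (5S)-5-[2-(tert-butyldiphenylsilyloxy)ethyl]-N-methoxy-N,5-dimethylcyclopent-1-ene-1-carboxamide | CON(C)C(=O)C1=CCC[C@@]1(C)CCO[Si](c2ccccc2)(c3ccccc3)C(C)(C)C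
F7 | step 8 | (4-methylpent-4-en-1-yl)magnesium bromide | C=C(C)CCC[Mg]Br
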